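In both runs starting complex falls and then climbs back: the violet flask holds 71.1% at 4.00 d against 61.8% at 0.333 d. So exchange runs backwards, and complex is lost by another way.

all flasks: starting complex 0.10 M

| charge | incoming ligand | remark | time |
|---|---|---|---|
| violet | 0.60 equiv | the very flask that is asked about, followed so far |  |
| grey | 0.30 equiv | run made earlier |  |
| flask | 0.600 equiv |  | 8.0 d |

| run | time / d | complex with one exchanged / % | starting complex / % |
|---|---|---|---|
| violet | 0.104 | 23.6 | 71.4 |
| violet | 0.333 | 32.4 | 61.8 |
| violet | 1.25 | 26.7 | 62.4 |
| violet | 4.00 | 7.5 | 71.1 |
| grey | 0.104 | 13.7 | 84.4 |
| grey | 0.417 | 17.9 | 78.6 |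
| grey | 2.08 | 11.8 | 81.9 |
| grey | 8.00 | 3.2 | 85.3 |

(readings scatter by 0.5 percentage points)
- time, not beyond 8.0 d, at which the flask holds most complex with one exchanged
- the amount of complex with one exchanged, in percent of the starting complex charged, at that time
- complex with one exchanged is meant together with its crystals
- solid, in amounts per volume of the solution: crystals
- the analysis behind the earlier runs scatters by 0.5 percentage points, standard deviation
- steps that have been proposed: complex with one exchanged + incoming ligand <-> leaving ligand + complex with two exchanged; starting complex + incoming ligand <-> leaving ligand + complex with one exchanged; complex with one exchanged + incoming ligand -> over-reaction product; crystals <-> complex with one exchanged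

The grey run has lost 14.7% of its starting complex at 8.00 d. Counting its whole charge of incoming ligand as spent by then gives 2.04 of incoming ligand per complex lost. This ligand price is a ratio of end amounts, not of rates, so it serves for the end of a run and says nothing of the way there. It fits the proposed path, in which a complex takes up two ligands on its way to over-reaction product. The flask should therefore end near 70.6% starting complex, with [complex with one exchanged] passing through a maximum on the way. My own reckoning puts that top close to the reading of 32.4% at 0.333 d.

The forecast says 0.4 d and 33%, with “one early maximum, and nothing later recovers it”. The flask gives 0.422 d and 33.3%.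

    complex with one exchanged + incoming ligand ⇌ leaving ligand + complex with two exchanged (K = 0.330, k = 0.00200 L mol⁻¹ s⁻¹)
    starting complex + incoming ligand ⇌ leaving ligand + complex with one exchanged (K = 0.360, k = 0.00120 L mol⁻¹ s⁻¹)
    complex with one exchanged + incoming ligand → over-reaction product (k = 6.40 × 10⁻⁴ L mol⁻¹ s⁻¹)
    crystals ⇌ complex with one exchanged, rate k4*(cs4 - [complex with one exchanged]) while solid is left; crystals form when [complex with one exchanged] > cs4 (solubility = 7.80 mM, k = 7.10 × 10⁻⁴ s⁻¹)

At 0.0321 d dissolved complex with one exchanged is made 1.22 times as fast as it is used up. At 8.00 d that ratio is 0.141, and the flask holds 70.3% starting complex. With 2.40 equiv, the price gives 1.18 times the ligand needed, so starting complex is the limiting reagent and 15.0% of the ligand stays. That flask ends with 1.3% starting complex, 18% of its ligand and 98.5% over-reaction product.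

All runs come from a simulation on assumed constants; scatter was added.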